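The ratio of the product concentration in the alpha run to that in the gamma run at 15.0 min is 0.903, although their charges of substrate stand in the ratio 0.318. Percentages hide this, so the readings are best turned into concentrations: in these two flasks product forms at nearly the same pace from very different [substrate], which is close to zero order in substrate.

| setting | alpha | gamma | delta | Friday's | Sunday's |
|---|---|---|---|---|---|
| substrate | 0.035 M | 0.11 M | 0.086 M | 0.030 M | 0.086 M |
| coupling partner | 0.112 M | 0.112 M | 0.112 M | 0.112 M | 0.112 M |
| initiator | 7.5 mM | 7.5 mM | 5.2 mM | 5.0 mM | 7.5 mM |
| remark | run made earlier | run made earlier | run made earlier |  |  |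
| time |  |  |  | 20 min | 20 min |

| run | time / min | product / % | substrate / % |
|---|---|---|---|
| alpha | 0.833 | 7 | 94 |
| alpha | 2.00 | 16 | 89 |
| alpha | 4.00 | 26 | 74 |
| alpha | 6.00 | 40 | 57 |
| alpha | 8.00 | 56 | 47 |
| alpha | 12.0 | 74 | 26 |
| alpha | 15.0 | 88 | 12 |
| gamma | 2.00 | 5 | 94 |
| gamma | 4.00 | 10 | 89 |
| gamma | 6.00 | 11 | 85 |
| gamma | 8.00 | 17 | 84 |
| gamma | 10.0 | 24 | 79 |
| gamma | 12.0 | 26 | 73 |
| gamma | 15.0 | 31 | 69 |
| delta | 1.00 | 1 | 98 |
| delta | 2.00 | 4 | 94 |
| delta | 4.00 | 11 | 89 |
| delta | 8.00 | 23 | 85 |
| delta | 15.0 | 32 | 65 |

(standard deviation of a reading: 1.5 percentage points)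



* the winner by amount of product, in percent of the substrate charged; "neither" if no more than 2 percentage points parts them (Friday's / Sunday's / neither)
* how much product is there at the end, in percent of the substrate charged: Friday's
* how much product is there at the end, in percent of the substrate charged: Sunday's

The gamma run, with 69 % of its substrate still present at 15.0 min, gives 2.27 mM min⁻¹. This is the product flux v, the concentration of product made per minute at 0.112 M of coupling partner and 7.5 mM of initiator. A second way uses a different flask: the alpha run up to 8.00 min gives 2.45 mM min⁻¹, a factor 1.08 from v, so the two agree and v is trusted. Read to its last point, however, the alpha run gives 2.05 mM min⁻¹, less than v. That way cheats, because its average reaches down to 12 % of substrate, close to the end of the charge.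

The useful rule is the demand ratio, v times the time divided by [substrate] as charged. Below one it reads as the fraction converted; above one, the demand exceeds the substrate charged. For the alpha run at 15.0 min it is 0.974, yet 88 % was read, so in that run the ratio stands above the reading. For Sunday's it is 0.529.

Friday's has less initiator than Sunday's, so logarithms are needed. The delta run gives 1.83 mM min⁻¹, and the logarithm of its flux ratio to v over that of its initiator ratio reads as an order of 0.585, a noisy reading. Friday's flux is then 1.79 mM min⁻¹, and its demand ratio 1.20, so the reckoning here expects Friday's close to complete, with a tail.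

The forecast gives 95 % for Friday's, 45 % for Sunday's and Friday's as the winner, with a rate “slowing gently with time”. Its Sunday's figure lies below the ratio reckoned here.

The flask gives 94.5 % for Friday's and 48.8 % for Sunday's, so Friday's holds more product.

    2 first chain carrier → ended chains B (k = 3.00 × 10⁸ M⁻¹ s⁻¹)
    substrate + initiating radical → capped initiator + first chain carrier (k = 3.40 × 10⁵ M⁻¹ s⁻¹)
    coupling partner + first chain carrier ⇌ product + second chain carrier (K = 1.40, k = 16000 M⁻¹ s⁻¹)
    initiator → 2 initiating radical (k = 0.00150 min⁻¹)
    substrate + second chain carrier → released group + first chain carrier (k = 4.60 × 10⁵ M⁻¹ s⁻¹)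
    2 second chain carrier → ended chains A (k = 1.20 × 10⁹ M⁻¹ s⁻¹)

Sunday's still holds 50.7 % of its substrate at 20 min, and its average flux of 2.10 mM min⁻¹ lies a little below v. The alpha, gamma and delta runs shared 0.112 M of coupling partner, so v belongs to that charge, and the forecast's 45 % belongs to it too: with 0.100 M or 0.124 M of coupling partner in Sunday's, the answer has moved by 5 points. Scaling v in proportion to coupling partner for the neighbour of Sunday's charged with 0.067 M gives a demand ratio of 0.316, and that flask ended at 29.4 % product.

(The data are calculated for an exercise.)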